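**Assumption:** (S)-(+)-linalool (coriandrol) is taken as purchasable in high ee; if its ee is insufficient it is upgraded before use. This route is a design that has not been run; selectivities are argued from precedent.

## Retrosynthetic overview

1. The butenolide ring is formed last: Pd-carbonylative lactonisation of a (Z)-γ-iodoallylic alcohol, itself made by hydroxyl-directed trans-hydroalumination/iodination of a propargylic alcohol.
2. The lactone stereocentre (R) comes from Noyori transfer hydrogenation of an alkynyl ketone, assembled by carbonylative Stille coupling (allyl chloride + CO + alkynylstannane).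
3. The allyl chloride comes from SeO2 oxidation of the (E)-methyl of the prenyl terminus of the chromene.
4. Key strategy: the chromene ring is formed first from (S)-linalool, which supplies the quaternary stereocentre and all ten side-chain carbons. Heck arylation, photocatalytic E→Z isomerisation and intramolecular Pd C–O coupling close the ring without ever breaking the C–O bond of the stereocentre.
5. The aryl partner is 3-bromo-4-chloro-5-methylphenol TIPS ether, from 3-bromo-5-methylphenol.

## Forward route

**Step 1**
Reactants: 1, 3-bromo-5-methylphenol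
Product: 2, 3-bromo-4-chloro-5-methylphenol
Conditions: SO2Cl2 (1.0 eq), cat. Ph2S/AlCl3, CH2Cl2, 0 °C → rt
Reagents that add atoms: sulfuryl chloride, ClS(Cl)(=O)=O
Why: Electrophilic aromatic chlorination para to OH, as in the PCMX-type chlorination of 3,5-disubstituted phenols; minor ortho isomers are removed by crystallisation.

**Step 2**
Reactants: 2
Product: 3, (3-bromo-4-chloro-5-methylphenoxy)triisopropylsilane
Conditions: TIPSCl, imidazole, DMF, rt
Reagents that add atoms: TIPSCl, CC(C)[Si](Cl)(C(C)C)C(C)C
Why: Standard phenol silylation; the aryl TIPS ether tolerates the Pd, carbonate, hydride and oxidant conditions that follow and is removed with fluoride at the end.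

**Step 3**
Reactants: 3; 4, (S)-linalool
Product: 5, (S,E)-1-[2-chloro-3-methyl-5-(triisopropylsilyloxy)phenyl]-3,7-dimethylocta-1,6-dien-3-ol
Conditions: Pd(OAc)2, P(o-tol)3, Et3N, DMF, 100 °C
Reagents that add atoms: none
Why: Mizoroki–Heck arylation of the monosubstituted vinyl group; C–Br reacts and C–Cl is untouched, β-H elimination gives the E-styrene, and the carbinol centre is not involved.

**Step 4**
Reactants: 5
Product: 6, (S,Z)-1-[2-chloro-3-methyl-5-(triisopropylsilyloxy)phenyl]-3,7-dimethylocta-1,6-dien-3-ol
Conditions: fac-Ir(ppy)3 (1 mol%), blue LEDs, degassed MeCN, rt; residual E isomer recycled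
Reagents that add atoms: none
Why: Triplet-sensitised contra-thermodynamic E→Z styrene isomerisation; the Z isomer is twisted out of conjugation by A1,3 strain between the ortho-chloroaryl and the quaternary carbinol, so it is not re-excited and accumulates.

**Step 5**
Reactants: 6
Product: 7, (S)-2,8-dimethyl-2-(4-methylpent-3-en-1-yl)-6-(triisopropylsilyloxy)-2H-chromene
Conditions: Pd2(dba)3, RockPhos (or t-BuBrettPhos), Cs2CO3, toluene, 90 °C
Reagents that add atoms: none
Why: Buchwald-type intramolecular C–O coupling of the tertiary alkoxide (no β-H) onto the aryl chloride. The C2 stereocentre is the linalool carbinol carbon with its C–O bond intact, so (S) is carried over.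

**Step 6**
Reactants: 7
Product: 8, (E)-5-[(S)-2,8-dimethyl-6-(triisopropylsilyloxy)-2H-chromen-2-yl]-2-methylpent-2-en-1-ol
Conditions: SeO2 (0.5 eq), t-BuOOH, cat. salicylic acid, CH2Cl2, rt; then NaBH4, MeOH, 0 °C
Reagents that add atoms: SeO2, O=[Se]=O; t-BuOOH, CC(C)(C)OO (oxygen source)
Why: Sharpless SeO2 allylic oxidation (ene/[2,3]) is selective for the (E)-methyl of the gem-dimethyl terminus; the borohydride returns over-oxidised enal to the alcohol. The chromene has no allylic C–H.

**Step 7**
Reactants: 8
Product: 9, (S)-2-[(E)-5-chloro-4-methylpent-3-en-1-yl]-2,8-dimethyl-6-(triisopropylsilyloxy)-2H-chromene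
Conditions: MsCl, LiCl, 2,4,6-collidine, DMF, 0 °C
Reagents that add atoms: LiCl, [Li+].[Cl-]
Why: Collington–Meyers conversion of a primary allylic alcohol to the chloride by SN2, without allylic transposition or E/Z loss.

**Step 8**
Reactants: 10, 5-bromo-2-methylpent-2-ene; 11, lithium acetylide–ethylenediamine complex
Product: 12, 6-methylhept-5-en-1-yne
Conditions: DMSO, 0 °C → rt
Reagents that add atoms: none (both reactants listed)
Why: SN2 alkylation of acetylide by a primary homoallylic bromide.

**Step 9**
Reactants: 12
Product: 13, tributyl(6-methylhept-5-en-1-yn-1-yl)stannane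
Conditions: n-BuLi, THF, −78 °C; then Bu3SnCl, → rt
Reagents that add atoms: Bu3SnCl, CCCC[Sn](Cl)(CCCC)CCCC
Why: Deprotonation of the terminal alkyne and stannylation.

**Step 10**
Reactants: 9; 13; carbon monoxide
Product: 14, (E)-1-[(S)-2,8-dimethyl-6-(triisopropylsilyloxy)-2H-chromen-2-yl]-4,12-dimethyltrideca-3,11-dien-7-yn-6-one
Conditions: Pd(dba)2, PPh3, CO (3–4 atm), THF, 50 °C; ynone used promptly
Reagents that add atoms: CO, [C-]#[O+]
Why: Stille carbonylative three-component coupling; CO inserts at the unsubstituted terminus of the π-allyl and the alkynyl group transfers from tin under neutral conditions, keeping the E-olefin and leaving the ketone deconjugated.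

**Step 11**
Reactants: 14
Product: 15, (3E,6R)-1-[(S)-2,8-dimethyl-6-(triisopropylsilyloxy)-2H-chromen-2-yl]-4,12-dimethyltrideca-3,11-dien-7-yn-6-ol
Conditions: Ru[(R,R)-TsDPEN](p-cymene) (16-electron amido complex, 1 mol%), i-PrOH, rt, no added base
Reagents that add atoms: none
Why: Noyori asymmetric transfer hydrogenation of an α,β-alkynyl ketone; the alkyne is the π-recognition element, so the (R,R) catalyst gives the (R)-propargylic alcohol under catalyst control.

**Step 12**
Reactants: 15
Product: 16, (3E,6R,7Z)-1-[(S)-2,8-dimethyl-6-(triisopropylsilyloxy)-2H-chromen-2-yl]-8-iodo-4,12-dimethyltrideca-3,7,11-trien-6-ol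
Conditions: Red-Al, THF, 0 °C → rt; then I2, −78 → 0 °C
Reagents that add atoms: iodine, II
Why: Hydroxyl-directed trans-hydroalumination gives a five-membered oxa-aluminacycle with Al on the distal alkyne carbon; iodinolysis with retention places I cis to the carbinol carbon, and the carbinol is untouched.

**Step 13**
Reactants: 16; carbon monoxide
Product: 17, (R)-5-{(E)-5-[(S)-2,8-dimethyl-6-(triisopropylsilyloxy)-2H-chromen-2-yl]-2-methylpent-2-en-1-yl}-3-(4-methylpent-3-en-1-yl)furan-2(5H)-one
Conditions: PdCl2(PPh3)2 (5 mol%), CO (1 atm), K2CO3, THF, rt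
Reagents that add atoms: CO, [C-]#[O+]
Why: Carbonylative lactonisation: oxidative addition to the vinyl iodide, CO insertion, and capture of the acyl-Pd by the cis hydroxyl give the α-alkyl butenolide. The C–O bond at the stereocentre is not broken, and the mild heterogeneous base avoids γ-epimerisation.

**Step 14**
Reactants: 17
Product: 18, tuberatolide B
Conditions: TBAF/AcOH (1:1), THF, 0 °C
Reagents that add atoms: none
Why: Buffered fluoride cleaves the aryl silyl ether without epimerising the butenolide γ-centre or ionising the chromene.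

## Compound list

| No. | Name | SMILES | Role |
|---|---|---|---|
| 1 | 3-bromo-5-methylphenol | Cc1cc(O)cc(Br)c1 | starting material |
| 2 | 3-bromo-4-chloro-5-methylphenol | Cc1cc(O)cc(Br)c1Cl | intermediate |
| 3 | TIPS ether of 2 | Cc1cc(O[Si](C(C)C)(C(C)C)C(C)C)cc(Br)c1Cl | intermediate |
| 4 | (S)-linalool | CC(C)=CCC[C@](C)(O)C=C | starting material |
| 5 | (S,E)-Heck product | CC(C)=CCC[C@](C)(O)/C=C/c1cc(O[Si](C(C)C)(C(C)C)C(C)C)cc(C)c1Cl | intermediate |
| 6 | (S,Z)-isomer of 5 | CC(C)=CCC[C@](C)(O)/C=C\c1cc(O[Si](C(C)C)(C(C)C)C(C)C)cc(C)c1Cl | intermediate |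
| 7 | (S)-chromene | CC(C)=CCC[C@@]1(C)C=Cc2cc(O[Si](C(C)C)(C(C)C)C(C)C)cc(C)c2O1 | intermediate |
| 8 | (E)-allylic alcohol | OC/C(C)=C/CC[C@@]1(C)C=Cc2cc(O[Si](C(C)C)(C(C)C)C(C)C)cc(C)c2O1 | intermediate |
| 9 | (E)-allylic chloride | ClC/C(C)=C/CC[C@@]1(C)C=Cc2cc(O[Si](C(C)C)(C(C)C)C(C)C)cc(C)c2O1 | intermediate |
| 10 | 5-bromo-2-methylpent-2-ene | CC(C)=CCCBr | starting material |
| 11 | lithium acetylide–ethylenediamine | [Li]C#C.NCCN | starting material |
| 12 | 6-methylhept-5-en-1-yne | CC(C)=CCCC#C | intermediate |
| 13 | tributyl(6-methylhept-5-en-1-ynyl)stannane | CC(C)=CCCC#C[Sn](CCCC)(CCCC)CCCC | intermediate |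
| 14 | ynone | CC(C)=CCCC#CC(=O)C/C(C)=C/CC[C@@]1(C)C=Cc2cc(O[Si](C(C)C)(C(C)C)C(C)C)cc(C)c2O1 | intermediate |
| 15 | (R)-propargylic alcohol | CC(C)=CCCC#C[C@H](O)C/C(C)=C/CC[C@@]1(C)C=Cc2cc(O[Si](C(C)C)(C(C)C)C(C)C)cc(C)c2O1 | intermediate |
| 16 | (R,Z)-γ-iodoallylic alcohol | CC(C)=CCC/C(I)=C/[C@H](O)C/C(C)=C/CC[C@@]1(C)C=Cc2cc(O[Si](C(C)C)(C(C)C)C(C)C)cc(C)c2O1 | intermediate |
| 17 | O-TIPS tuberatolide B | CC(C)=CCCC1=C[C@@H](C/C(C)=C/CC[C@@]2(C)C=Cc3cc(O[Si](C(C)C)(C(C)C)C(C)C)cc(C)c3O2)OC1=O | intermediate |
| 18 | tuberatolide B | CC(C)=CCCC1=C[C@@H](C/C(C)=C/CC[C@@]2(C)C=Cc3cc(O)cc(C)c3O2)OC1=O | target |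

## Summary

**Total steps:** 14.
**Longest linear sequence:** 12 (steps 1–7, 10–14); steps 8–9 are a two-step side branch.

**Steps most likely to fail, with fallbacks:**

1. **Steps 4–5 (Z-alkene and C–O closure on a hindered, electron-rich aryl chloride).** Risks are an incomplete photostationary state and slow oxidative addition. Fallback: build the Z-alkene from an alkyne. Geraniol is taken through Sharpless epoxidation (L-(+)-DET, giving the 2S,3S epoxide), conversion to the epoxy chloride, and n-BuLi elimination to (S)-3,7-dimethyloct-6-en-1-yn-3-ol. Sonogashira coupling with 3 and Lindlar reduction then give 6; alternatively, a 1-iodo-2-bromo arene allows Cu-mediated ring closure.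

2. **Step 10 (carbonylative Stille).** Risks are direct allyl–alkynyl coupling without CO, syn/anti π-allyl isomerisation eroding the E-olefin, and conjugation of the ynone. Fallback: avoid the π-allyl. Convert 9 to the allyl phenyl sulfone, α-lithiate and acylate with the Weinreb amide of 7-methyloct-6-en-2-ynoic acid, then desulfonylate with SmI2 to give 14.

3. **Step 11 (transfer hydrogenation of a β,γ-unsaturated ynone).** Risks are base-induced isomerisation into conjugation and lower ee with the allylic CH2 substituent. Fallback: set the carbinol by C–C bond formation instead of reduction. Alkylate a chiral N-glycolyl oxazolidinone (Crimmins/Evans) with 9, reduce to the α-alkoxy aldehyde, carry out Still–Gennari Z-olefination with the α-(4-methylpent-3-enyl)phosphonoacetate, then deprotect and lactonise to 17.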